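**Retrosynthetic overview**

The target is numbered as an octahydro-1H-indene: ring A (five-membered) = C1, C2, C3, C3a, C7a; ring B (six-membered) = C3a, C4, C5, C6, C7, C7a. The three esters, the C2 ketone, the C6 oxygen (allylic oxidation next to the C7 methylidene) and the epoxide are all adjusted late on hydrindanol 17.
Key disconnection: the bonds C3a–C7a and C5–C6 are formed together from the acyclic trienynal 15 by a Me2AlCl-promoted two-fold ene sequence (conjugate ene reaction, then type 2 carbonyl-ene reaction). Ring A closes first and ring B second in the same flask; the oxirane ring is closed later (step 14).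
Enabling feature: the exocyclic methylidene carbon on C7 of ring B, flanked by C7a and C6, is the mark of a prenyl (isopropylidene) terminus that has acted twice as ene donor; C3a–C4–C5 are the β-carbon, α-carbon and carbonyl carbon of an (E)-enal.
Precursor 15 comes from a thiazolidinethione aldol between an (S)-3-hydroxybutanoate unit and 4-methylpent-3-enal (sets C3, C2 and the side-chain carbinol), then Wittig olefination, α-iodination and Sonogashira coupling; the alkyne is the latent methyloxiranyl group.

Key step: step 10

Remark 1: the 2-methylbutanoate of the structure is read as the (2R)-ester and the 3-methylpent-2-enoate as the (2Z)-ester, and both acids are used in these forms.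
Remark 2: in the names, α is the face of H-7a and β the face of H-3a of the trans-fused core.

Step 1
Reactants: 1 (S)-3-hydroxybutanoic acid
Product: 3 (S)-3-(triethylsilyloxy)butanoic acid, via bis-silylated acid 2 (not isolated)
Conditions: Et3SiCl (2.2 equiv), imidazole, DMF, 0 °C to rt; then H2O/THF, rt
Reagents that add atoms: chlorotriethylsilane, CC[Si](Cl)(CC)CC
Why: silyl protection of alcohol and acid followed by selective hydrolysis of the labile silyl ester should leave the acid free and the silyl ether in place; the stereocenter is not touched.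

Step 2
Reactants: 3 (S)-3-(triethylsilyloxy)butanoic acid; 4 (R)-4-benzyl-1,3-thiazolidine-2-thione
Product: 5 N-acyl thiazolidinethione
Conditions: DCC, DMAP (cat.), CH2Cl2, 0 °C to rt
Reagents that add atoms: none
Why: carbodiimide N-acylation (Steglich-type coupling) should install the aldol auxiliary without touching the stereocenter.

Step 3
Reactants: 6 4-methylpent-3-en-1-ol
Product: 7 4-methylpent-3-enal
Conditions: Dess–Martin periodinane, NaHCO3, CH2Cl2, 0 °C; used at once
Reagents that add atoms: none
Why: Dess–Martin oxidation should give the β,γ-unsaturated aldehyde under buffered conditions that do not move the double bond into conjugation.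

Step 4
Reactants: 5 N-acyl thiazolidinethione; 7 4-methylpent-3-enal
Product: 8 syn-aldol adduct
Conditions: TiCl4 (1.05 equiv), i-Pr2NEt (1.1 equiv), N-methylpyrrolidinone (1 equiv), CH2Cl2, 0 °C; then 7, −78 to 0 °C
Reagents that add atoms: none
Why: titanium thiazolidinethione aldol reaction (Crimmins aldol, Evans-syn mode): the chlorotitanium Z-enolate should add through a Zimmerman–Traxler chair on the face away from the benzyl group of the (R)-auxiliary, which sets the new carbinol carbon and the α-carbon as the 2,3-syn pair (future C2 and C3) under auxiliary control.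

Step 5
Reactants: 8 syn-aldol adduct
Product: 9 triisopropylsilyl ether
Conditions: i-Pr3SiOTf, 2,6-lutidine, CH2Cl2, −78 to 0 °C
Reagents that add atoms: triisopropylsilyl trifluoromethanesulfonate, CC(C)[Si](OS(=O)(=O)C(F)(F)F)(C(C)C)C(C)C
Why: silyl triflate protection of the hindered secondary alcohol should give an ether much less labile than the triethylsilyl ether, which allows the two oxygens to be told apart at the end.

Step 6
Reactants: 9 triisopropylsilyl ether
Product: 10 α-branched aldehyde
Conditions: i-Bu2AlH (1.2 equiv), CH2Cl2, −78 °C; aqueous potassium sodium tartrate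
Reagents that add atoms: none
Why: reductive cleavage of the N-acyl thiazolidinethione by i-Bu2AlH should stop at the aldehyde through a stable tetrahedral aluminium intermediate and return auxiliary 4, the α-stereocenter being kept by cold, non-basic handling.

Step 7
Reactants: 10 α-branched aldehyde; 11 (triphenylphosphoranylidene)acetaldehyde
Product: 12 (E)-enal
Conditions: toluene, 60 °C
Reagents that add atoms: none
Why: Wittig olefination with the stabilised formyl ylide should give the (E)-enal under neutral conditions that do not epimerise the aldehyde α-carbon.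

Step 8
Reactants: 12 (E)-enal
Product: 13 (Z)-2-iodoenal
Conditions: I2, K2CO3, DMAP (0.2 equiv), THF/H2O, rt
Reagents that add atoms: iodine, [I][I]
Why: DMAP-catalysed α-iodination of an enal (conjugate addition of DMAP, iodination of the enolate, elimination; Baylis–Hillman-type mechanism) should give the (Z)-2-iodoenal in which the formyl group stays trans to the chain.

Step 9
Reactants: 13 (Z)-2-iodoenal; 14 ethynyltrimethylsilane
Product: 15 trienynal
Conditions: PdCl2(PPh3)2 (5 mol%), CuI (10 mol%), i-Pr2NH, THF, 0 °C to rt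
Reagents that add atoms: none
Why: Sonogashira coupling of the α-iodoenal should proceed with retention of alkene geometry and place a Lewis-acid-inert alkyne cis to the chain as the latent C4 substituent.

Step 10
Reactants: 15 trienynal
Product: 17 5β-hydroxy-7-methylidene hydrindane (silylalkyne), via monocyclic ene aldehyde 16 (not isolated)
Conditions: Me2AlCl (2.2 equiv), CH2Cl2, −78 to 0 °C
Reagents that add atoms: none
Why: Me2AlCl binds the enal oxygen and the prenyl double bond adds through its CH carbon (C7a) to the enal β-carbon (C3a) while a methyl hydrogen passes to the α-carbon (C4) (Lewis-acid-promoted intramolecular conjugate ene reaction of a 1,6-diene), after which the aluminium-bound aldehyde of 16 is attacked by the new isopropenyl CH2 (C6) with transfer of the second methyl hydrogen to oxygen (type 2 intramolecular carbonyl-ene reaction), leaving the C7 methylidene. The closest known reaction type is the Me2AlCl-promoted two-fold ene ([3+3]) annulation of enals by alkylidene donors, made doubly intramolecular here. Ring A closes in a 5-exo mode onto the enal β-carbon (the enal double bond lies outside the new ring), and ring B closes as a six-membered ring through a bicyclic chair in which the tether sits on the central carbon of the ene unit. C3a is controlled by allylic 1,3-strain at the existing C3 centre (C3–H eclipses the enal, so C7a adds anti to the silyloxyethyl group), C7a by the trans-diequatorial transition state usual for Lewis-acid ene cyclisation of 1,6-dienes, C4 by suprafacial delivery of carbon and hydrogen to the (E)-enal with the alkynyl group ending equatorial, and C5 by the closed ene transition state that holds the carbonyl oxygen axial over the ene unit (5β-OH). The step needs the ene pathway to win over collapse of the polarised intermediate to a dihydropyran or cyclobutane and over proton loss into the ring; the two methyl groups held 1,5 to the accepting atoms, the use of Me2AlCl (which ends as the aluminium alkoxide with loss of methane and scavenges protons) and the Lewis-acid-inert alkynyl and silyl ether groups should secure this.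

Step 11
Reactants: 17 5β-hydroxy-7-methylidene hydrindane (silylalkyne)
Product: 18 terminal alkyne
Conditions: K2CO3 (0.2 equiv), MeOH, rt
Reagents that add atoms: none
Why: base-catalysed methanolysis of the alkynyl C–Si bond (protodesilylation) should free the terminal alkyne without touching the silyl ethers or any stereocenter.

Step 12
Reactants: 18 terminal alkyne
Product: 21 4β-acetyl-5β-hydroxy hydrindane, via dimethylsilyl ether 19 (not isolated), via cyclic alkenylsiloxane 20 (not isolated)
Conditions: (HMe2Si)2NH, 60 °C; then Pt2[(CH2=CHSiMe2)2O]3 (cat., zerovalent platinum), THF, rt; then H2O2, KHCO3, THF/MeOH, rt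
Reagents that add atoms: 1,1,3,3-tetramethyldisilazane, C[SiH](C)N[SiH](C)C (its silicon is present only in 19 and 20); hydrogen peroxide, OO
Why: silyl-tethered intramolecular hydrosilylation (5-exo-dig, syn) should place silicon on the internal alkyne carbon and Tamao–Fleming oxidation should turn that C–Si bond into the ketone, a regiocontrolled alkyne hydration that the neighbouring hydroxyl directs instead of diverting; C4 keeps its equatorial (more stable) configuration.

Step 13
Reactants: 21 4β-acetyl-5β-hydroxy hydrindane
Product: 22 chloromethyl ketone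
Conditions: LiN(SiMe3)2 (2.2 equiv), THF, −78 °C; N-chlorosuccinimide, −78 °C; NH4Cl (aq) at −78 °C
Reagents that add atoms: N-chlorosuccinimide, O=C1CCC(=O)N1Cl
Why: kinetic deprotonation at the unhindered methyl group and chlorination of the lithium enolate (enolate α-halogenation) should give the chloromethyl ketone, the cold quench preventing O-alkylation by the C5 alkoxide and epimerisation at C4.

Step 14
Reactants: 22 chloromethyl ketone
Product: 24 5β-hydroxy epoxide, via chlorohydrin 23 (not isolated)
Conditions: MeMgBr (3 equiv), THF, −78 °C; NH4Cl (aq); then K2CO3, MeOH, 0 °C to rt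
Reagents that add atoms: methylmagnesium bromide, C[Mg]Br
Why: chelation-controlled Grignard addition (Cram chelate model): the magnesium alkoxide of the axial C5 hydroxyl should bind the ketone oxygen in a cis-fused six-membered chelate and methyl should add to its convex face (away from C3a), which sets the quaternary carbon as (S), after which base closes the oxirane by 3-exo-tet displacement of chloride without touching that centre.

Step 15
Reactants: 24 5β-hydroxy epoxide
Product: 26 5α-hydroxy epoxide, via 5-ketone 25 (not isolated)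
Conditions: Dess–Martin periodinane, NaHCO3, CH2Cl2, 0 °C; filter, concentrate; NaBH4, MeOH, −40 °C
Reagents that add atoms: none
Why: oxidation–reduction inversion: Dess–Martin oxidation and then axial hydride delivery by NaBH4 from the β face of the cyclohexanone (only one syn-axial hydrogen on that face) should give the equatorial 5α-alcohol, whatever C5 ratio step 10 has given.

Step 16
Reactants: 27 ethyl pent-2-ynoate
Product: 28 ethyl (2Z)-3-methylpent-2-enoate
Conditions: Me2CuLi, THF, −78 °C; MeOH at −78 °C, then NH4Cl (aq)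
Reagents that add atoms: lithium dimethylcuprate, [Li+].C[Cu-]C
Why: syn carbocupration of the ynoate and cold protonation of the alkenylcuprate should place methyl and hydrogen cis, which gives the (Z)-enoate (ethyl cis to the ester) stereospecifically.

Step 17
Reactants: 28 ethyl (2Z)-3-methylpent-2-enoate
Product: 29 (2Z)-3-methylpent-2-enoic acid
Conditions: LiOH, THF/H2O, rt; then 1 M HCl to pH 2
Reagents that add atoms: lithium hydroxide, [Li+].[OH-]
Why: ester saponification should give the acid with the trisubstituted alkene geometry unchanged, since aqueous hydroxide does not deprotonate the γ-position.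

Step 18
Reactants: 26 5α-hydroxy epoxide; 29 (2Z)-3-methylpent-2-enoic acid
Product: 30 C5 (Z)-enoate
Conditions: DCC, DMAP (0.3 equiv), CH2Cl2, 0 °C to rt
Reagents that add atoms: none
Why: Steglich esterification should acylate the only free hydroxyl with retention at C5, the β,β-disubstituted enoate keeping its geometry under these mild conditions.

Step 19
Reactants: 30 C5 (Z)-enoate
Product: 31 6α-hydroxy C5 ester
Conditions: SeO2 (0.5 equiv), t-BuOOH (3 equiv), CH2Cl2, rt
Reagents that add atoms: tert-butyl hydroperoxide, CC(C)(C)OO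
Why: SeO2/t-BuOOH allylic hydroxylation (ene reaction, then 2,3-sigmatropic shift) of the 1,1-disubstituted methylidene should oxidise the allylic CH2 (C6) in preference to the ring-fusion CH and deliver oxygen to the axial α position, cis to the C5 ester, with the double bond back at C7.

Step 20
Reactants: 31 6α-hydroxy C5 ester; 32 (R)-2-methylbutanoic acid
Product: 33 C5,C6 diester
Conditions: DCC, DMAP, CH2Cl2, 0 °C to rt
Reagents that add atoms: none
Why: Steglich esterification of the axial allylic alcohol should proceed with retention, the α-stereocenter of the simple alkanoic acid not being activated enough to racemise.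

Step 21
Reactants: 33 C5,C6 diester
Product: 34 side-chain alcohol
Conditions: Bu4NF (1.1 equiv), AcOH (1.1 equiv), THF, 0 °C
Reagents that add atoms: none
Why: buffered fluoride desilylation should remove the triethylsilyl ether much faster than the hindered triisopropylsilyl ether and leave esters and epoxide intact.

Step 22
Reactants: 34 side-chain alcohol
Product: 35 side-chain acetate
Conditions: Ac2O, pyridine, DMAP (cat.), CH2Cl2, 0 °C to rt
Reagents that add atoms: acetic anhydride, CC(=O)OC(C)=O
Why: acetylation of the only free hydroxyl should proceed with retention.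

Step 23
Reactants: 35 side-chain acetate
Product: 36 C2 alcohol
Conditions: Bu4NF, AcOH (1:1), THF, rt
Reagents that add atoms: none
Why: buffered fluoride cleavage of the triisopropylsilyl ether should free the C2 hydroxyl, the acetic acid buffer suppressing 1,3-acetyl migration and epoxide opening.

Step 24
Reactants: 36 C2 alcohol
Product: 37 target CNP0262178.2
Conditions: Dess–Martin periodinane, NaHCO3, CH2Cl2, 0 °C to rt
Reagents that add atoms: none
Why: Dess–Martin oxidation should give the cyclopentanone under buffered conditions that neither eliminate the β-acetoxy group nor epimerise C3, whose side chain already sits trans to its neighbours.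

**Compound list**

1 | (S)-3-hydroxybutanoic acid | C[C@H](O)CC(=O)O | starting material
2 | triethylsilyl (S)-3-(triethylsilyloxy)butanoate | C[C@H](O[Si](CC)(CC)CC)CC(=O)O[Si](CC)(CC)CC | intermediate
3 | (S)-3-(triethylsilyloxy)butanoic acid | C[C@H](O[Si](CC)(CC)CC)CC(=O)O | intermediate
4 | (R)-4-benzyl-1,3-thiazolidine-2-thione | S=C1N[C@H](Cc2ccccc2)CS1 | starting material
5 | (R)-4-benzyl-3-[(S)-3-(triethylsilyloxy)butanoyl]-1,3-thiazolidine-2-thione | C[C@H](O[Si](CC)(CC)CC)CC(=O)N1[C@H](Cc2ccccc2)CSC1=S | intermediate
6 | 4-methylpent-3-en-1-ol | CC(C)=CCCO | starting material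
7 | 4-methylpent-3-enal | CC(C)=CCC=O | intermediate
8 | (R)-4-benzyl-3-{(2S,3S)-3-hydroxy-6-methyl-2-[(1S)-1-(triethylsilyloxy)ethyl]hept-5-enoyl}-1,3-thiazolidine-2-thione | CC(C)=CC[C@H](O)[C@@H]([C@H](C)O[Si](CC)(CC)CC)C(=O)N1[C@H](Cc2ccccc2)CSC1=S | intermediate
9 | (R)-4-benzyl-3-{(2R,3S)-6-methyl-2-[(1S)-1-(triethylsilyloxy)ethyl]-3-(triisopropylsilyloxy)hept-5-enoyl}-1,3-thiazolidine-2-thione | CC(C)=CC[C@H](O[Si](C(C)C)(C(C)C)C(C)C)[C@@H]([C@H](C)O[Si](CC)(CC)CC)C(=O)N1[C@H](Cc2ccccc2)CSC1=S | intermediate
10 | (2R,3S)-6-methyl-2-[(1S)-1-(triethylsilyloxy)ethyl]-3-(triisopropylsilyloxy)hept-5-enal | CC(C)=CC[C@H](O[Si](C(C)C)(C(C)C)C(C)C)[C@@H]([C@H](C)O[Si](CC)(CC)CC)C=O | intermediate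
11 | (triphenylphosphoranylidene)acetaldehyde | O=CC=P(c1ccccc1)(c1ccccc1)c1ccccc1 | starting material
12 | (2E,4R,5S)-8-methyl-4-[(1S)-1-(triethylsilyloxy)ethyl]-5-(triisopropylsilyloxy)nona-2,7-dienal | CC(C)=CC[C@H](O[Si](C(C)C)(C(C)C)C(C)C)[C@@H]([C@H](C)O[Si](CC)(CC)CC)/C=C/C=O | intermediate
13 | (2Z,4R,5S)-2-iodo-8-methyl-4-[(1S)-1-(triethylsilyloxy)ethyl]-5-(triisopropylsilyloxy)nona-2,7-dienal | CC(C)=CC[C@H](O[Si](C(C)C)(C(C)C)C(C)C)[C@@H]([C@H](C)O[Si](CC)(CC)CC)/C=C(/C=O)I | intermediate
14 | ethynyltrimethylsilane | C#C[Si](C)(C)C | starting material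
15 | (2E,4R,5S)-8-methyl-4-[(1S)-1-(triethylsilyloxy)ethyl]-5-(triisopropylsilyloxy)-2-[(trimethylsilyl)ethynyl]nona-2,7-dienal | CC(C)=CC[C@H](O[Si](C(C)C)(C(C)C)C(C)C)[C@@H]([C@H](C)O[Si](CC)(CC)CC)/C=C(/C=O)C#C[Si](C)(C)C | intermediate
16 | monocyclic ene aldehyde: cyclopentane with four contiguous all-trans substituents, namely prop-1-en-2-yl (on future C7a), the CH(C≡C–SiMe3)CHO chain (on future C3a, chain carbon configured as C4 of 17), (1S)-1-(triethylsilyloxy)ethyl and OSi(i-Pr)3 | C=C(C)[C@H]1C[C@H](O[Si](C(C)C)(C(C)C)C(C)C)[C@@H]([C@H](C)O[Si](CC)(CC)CC)[C@@H]1[C@@H](C#C[Si](C)(C)C)C=O | intermediate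
17 | trans-fused 7-methylideneoctahydro-1H-inden-5-ol (H-3a β, H-7a α) with 2α-OSi(i-Pr)3, 3β-[(1S)-1-(triethylsilyloxy)ethyl], 4β-[(trimethylsilyl)ethynyl] and 5β-OH (axial) | C=C1[C@H]2C[C@H](O[Si](C(C)C)(C(C)C)C(C)C)[C@@H]([C@H](C)O[Si](CC)(CC)CC)[C@@H]2[C@@H](C#C[Si](C)(C)C)[C@@H](O)C1 | intermediate
18 | as 17 with 4β-ethynyl | C=C1[C@H]2C[C@H](O[Si](C(C)C)(C(C)C)C(C)C)[C@@H]([C@H](C)O[Si](CC)(CC)CC)[C@@H]2[C@@H](C#C)[C@@H](O)C1 | intermediate
19 | 5β-O-dimethylsilyl ether of 18 | C=C1[C@H]2C[C@H](O[Si](C(C)C)(C(C)C)C(C)C)[C@@H]([C@H](C)O[Si](CC)(CC)CC)[C@@H]2[C@@H](C#C)[C@@H](O[SiH](C)C)C1 | intermediate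
20 | cyclic alkenylsiloxane: 2,2-dimethyl-3-methylidene-1,2-oxasilolane cis-fused across C4–C5 (silicon on the former internal alkyne carbon, oxygen on C5) | C=C1[C@H]2C[C@H](O[Si](C(C)C)(C(C)C)C(C)C)[C@@H]([C@H](C)O[Si](CC)(CC)CC)[C@@H]2[C@H]3C(=C)[Si](C)(C)O[C@H]3C1 | intermediate
21 | as 17 with 4β-acetyl (5β-OH) | C=C1[C@H]2C[C@H](O[Si](C(C)C)(C(C)C)C(C)C)[C@@H]([C@H](C)O[Si](CC)(CC)CC)[C@@H]2[C@@H](C(C)=O)[C@@H](O)C1 | intermediate
22 | as 17 with 4β-(chloroacetyl) (5β-OH) | C=C1[C@H]2C[C@H](O[Si](C(C)C)(C(C)C)C(C)C)[C@@H]([C@H](C)O[Si](CC)(CC)CC)[C@@H]2[C@@H](C(=O)CCl)[C@@H](O)C1 | intermediate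
23 | as 17 with 4β-[(2S)-1-chloro-2-hydroxypropan-2-yl] (5β-OH) | C=C1[C@H]2C[C@H](O[Si](C(C)C)(C(C)C)C(C)C)[C@@H]([C@H](C)O[Si](CC)(CC)CC)[C@@H]2[C@@H]([C@@](O)(C)CCl)[C@@H](O)C1 | intermediate
24 | as 17 with 4β-[(2S)-2-methyloxiran-2-yl] (5β-OH, axial) | C=C1[C@H]2C[C@H](O[Si](C(C)C)(C(C)C)C(C)C)[C@@H]([C@H](C)O[Si](CC)(CC)CC)[C@@H]2[C@@H]([C@@]2(C)CO2)[C@@H](O)C1 | intermediate
25 | 5-ketone of 24 | C=C1[C@H]2C[C@H](O[Si](C(C)C)(C(C)C)C(C)C)[C@@H]([C@H](C)O[Si](CC)(CC)CC)[C@@H]2[C@@H]([C@@]2(C)CO2)C(=O)C1 | intermediate
26 | C5 epimer of 24: 5α-OH (equatorial) | C=C1[C@H]2C[C@H](O[Si](C(C)C)(C(C)C)C(C)C)[C@@H]([C@H](C)O[Si](CC)(CC)CC)[C@@H]2[C@@H]([C@@]2(C)CO2)[C@H](O)C1 | intermediate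
27 | ethyl pent-2-ynoate | CCC#CC(=O)OCC | starting material
28 | ethyl (2Z)-3-methylpent-2-enoate | CCOC(=O)/C=C(/C)CC | intermediate
29 | (2Z)-3-methylpent-2-enoic acid | OC(=O)/C=C(/C)CC | intermediate
30 | (2Z)-3-methylpent-2-enoate of 26 at the 5α-oxygen | C=C1[C@H]2C[C@H](O[Si](C(C)C)(C(C)C)C(C)C)[C@@H]([C@H](C)O[Si](CC)(CC)CC)[C@@H]2[C@@H]([C@@]2(C)CO2)[C@H](OC(=O)/C=C(/C)CC)C1 | intermediate
31 | as 30 with 6α-OH (axial, cis to the C5 ester) | C=C1[C@H]2C[C@H](O[Si](C(C)C)(C(C)C)C(C)C)[C@@H]([C@H](C)O[Si](CC)(CC)CC)[C@@H]2[C@@H]([C@@]2(C)CO2)[C@H](OC(=O)/C=C(/C)CC)[C@@H]1O | intermediate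
32 | (R)-2-methylbutanoic acid | CC[C@@H](C)C(=O)O | starting material
33 | as 31 with the 6α-oxygen acylated by (2R)-2-methylbutanoyl | C=C1[C@H]2C[C@H](O[Si](C(C)C)(C(C)C)C(C)C)[C@@H]([C@H](C)O[Si](CC)(CC)CC)[C@@H]2[C@@H]([C@@]2(C)CO2)[C@H](OC(=O)/C=C(/C)CC)[C@@H]1OC(=O)[C@H](C)CC | intermediate
34 | as 33 with 3β-[(1S)-1-hydroxyethyl] | C=C1[C@H]2C[C@H](O[Si](C(C)C)(C(C)C)C(C)C)[C@@H]([C@H](C)O)[C@@H]2[C@@H]([C@@]2(C)CO2)[C@H](OC(=O)/C=C(/C)CC)[C@@H]1OC(=O)[C@H](C)CC | intermediate
35 | as 33 with 3β-[(1S)-1-acetoxyethyl] | C=C1[C@H]2C[C@H](O[Si](C(C)C)(C(C)C)C(C)C)[C@@H]([C@H](C)OC(C)=O)[C@@H]2[C@@H]([C@@]2(C)CO2)[C@H](OC(=O)/C=C(/C)CC)[C@@H]1OC(=O)[C@H](C)CC | intermediate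
36 | as 35 with 2α-OH | C=C1[C@H]2C[C@H](O)[C@@H]([C@H](C)OC(C)=O)[C@@H]2[C@@H]([C@@]2(C)CO2)[C@H](OC(=O)/C=C(/C)CC)[C@@H]1OC(=O)[C@H](C)CC | intermediate
37 | (3R,3aS,4R,5S,6R,7aS)-3-[(1S)-1-acetoxyethyl]-7-methylidene-4-[(2S)-2-methyloxiran-2-yl]-6-{[(2R)-2-methylbutanoyl]oxy}-2-oxooctahydro-1H-inden-5-yl (2Z)-3-methylpent-2-enoate | C=C1[C@H]2CC(=O)[C@@H]([C@H](C)OC(C)=O)[C@@H]2[C@@H]([C@@]2(C)CO2)[C@H](OC(=O)/C=C(/C)CC)[C@@H]1OC(=O)[C@H](C)CC | target

**Step count and risks**

Total step count: 24 (steps 3, 16 and 17 make the two side components). Longest linear sequence: 21 steps (1, 2, 4 to 15, 18 to 24).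

Steps most likely to fail:

Step 10. The cascade may stall after ring A, or the aluminium-bound aldehyde may be lost to chloride capture of the tertiary cation, proton loss into the ring or collapse of the polarised intermediate to a dihydropyran before ring B closes. The configurations at C5 and C4 matter less, because C5 is reset in step 15 and C4 is an epimerisable ketone α-carbon in 21. Fallback: the two bond formations are separated and the second is made by a different reaction type. The reaction is run with 1.1 equiv of Me2AlCl and quenched at −78 °C to isolate the monocyclic aldehyde 16, from which the fallback sets out. Selenium-catalysed ene-type allylic chlorination of the isopropenyl group (N-chlorosuccinimide, PhSeCl cat., CH2Cl2, rt) should give the 2-(chloromethyl)allyl aldehyde F1. An intramolecular Nozaki–Hiyama allylation (CrCl2, THF, rt) should then close ring B through the same bicyclic chair, with regeneration of the methylidene, and give 17, where the main route is rejoined at step 11.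

Step 14. The sense or level of facial selectivity of the methyl addition may differ from the chelate model if a non-chelated addition competes, which would give the wrong configuration at the quaternary oxirane carbon. Fallback: the roles of the two carbon substituents are exchanged, so that the same preferred face leads to the other configuration. The fallback sets out from methyl ketone 21 and omits step 13. Addition of LiCH2Cl (generated from ClCH2I and MeLi·LiBr, THF, −78 °C) should give the lithium alkoxide of chlorohydrin 23, which closes on warming to epoxide 24, where the route is rejoined at step 15. This fallback makes no new compound (F0).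

Step 19. The allylic oxidation may attack the ring-fusion C–H instead of C6, run on to the enone, give the equatorial alcohol or open the epoxide under the mildly acidic selenium conditions. Fallback: the C6 oxygen is brought in by enolate chemistry before C5 is reduced. The fallback sets out from ketone 25, isolated after the oxidation stage of step 15. Kinetic silylation (LiN(SiMe3)2, Me3SiCl, THF, −78 °C) should give the silyl dienol ether F2 by deprotonation at the allylic C6. Rubottom oxidation with dimethyldioxirane (acetone, −78 °C) and mild desilylation should give the 6α-hydroxy ketone F3 by axial attack. Steglich esterification with 32 should give the acyloxy ketone F4. NaBH4 (MeOH, −40 °C) should reduce C5 from the β face to the 5α-alcohol F5. Steglich esterification with 29 then gives 33, where the route is rejoined at step 21.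

**Further compounds**

F1 | step 10 | 2-(chloromethyl)allyl analogue of 16 (3-chloroprop-1-en-2-yl in place of prop-1-en-2-yl) | C=C(CCl)[C@H]1C[C@H](O[Si](C(C)C)(C(C)C)C(C)C)[C@@H]([C@H](C)O[Si](CC)(CC)CC)[C@@H]1[C@@H](C#C[Si](C)(C)C)C=O
F0 | step 14 | none | none
F2 | step 19 | trimethylsilyl dienol ether of 25 (C5=C6 enol ether conjugated to the C7 methylidene) | C=C1[C@H]2C[C@H](O[Si](C(C)C)(C(C)C)C(C)C)[C@@H]([C@H](C)O[Si](CC)(CC)CC)[C@@H]2[C@@H]([C@@]2(C)CO2)C(O[Si](C)(C)C)=C1
F3 | step 19 | 6α-hydroxy derivative of ketone 25 | C=C1[C@H]2C[C@H](O[Si](C(C)C)(C(C)C)C(C)C)[C@@H]([C@H](C)O[Si](CC)(CC)CC)[C@@H]2[C@@H]([C@@]2(C)CO2)C(=O)[C@@H]1O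
F4 | step 19 | (2R)-2-methylbutanoate of F3 | C=C1[C@H]2C[C@H](O[Si](C(C)C)(C(C)C)C(C)C)[C@@H]([C@H](C)O[Si](CC)(CC)CC)[C@@H]2[C@@H]([C@@]2(C)CO2)C(=O)[C@@H]1OC(=O)[C@H](C)CC
F5 | step 19 | 5α-alcohol from F4 (C6 ester, free C5 hydroxyl) | C=C1[C@H]2C[C@H](O[Si](C(C)C)(C(C)C)C(C)C)[C@@H]([C@H](C)O[Si](CC)(CC)CC)[C@@H]2[C@@H]([C@@]2(C)CO2)[C@H](O)[C@@H]1OC(=O)[C@H](C)CC
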